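**Retrosynthetic overview** (core ring numbered C1 = CH–CH2O‑acyl, C2 = CH–CH3, C3 = CH–O‑acyl, C4 = CH2, C5 = CH–CH(CH2OH)2)
1. Last disconnection: each dialdehyde arm is released by periodate cleavage of a cyclopentane‑cis‑1,2‑diol, so the target comes from hexaol 31, i.e. from core diol 19 and two equivalents of acid 28; the free 1,3‑diol is inert to periodate.
2. The core cyclopentane is the only ring that is formed: a one‑step [3+2] annulation of the acyclic, achiral dienyl malonate 8 with benzyl vinyl ether 9 makes C4–C5 and C2–C3.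
3. Enabling feature: C4–C3(O) is an enol‑ether (acetaldehyde) unit; C5 carries CH(CH2OH)2, a reduced malonate, so C5 is the β‑carbon of an alkylidene malonate; C2 is γ to the exocyclic CH2O carbon on C1, so C2 is the nucleophilic end of a crotylsilane whose CH2Si carbon becomes that CH2O carbon. The substituents on C5, C2 and C3 are all pseudoequatorial (C5/C2 cis, C2/C3 trans).
4. C1 is set afterwards under thermodynamic control (hydroboration, oxidation, epimerisation of the aldehyde to the all‑trans array); the malonate is reduced and masked as an acetonide.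
5. Acid 28 comes from the ribose‑derived enone 20 (ring bought, not formed): hydrogenation, convex‑face enolate alkylation, Wittig ethylidenation, saponification.

Key step: step 4

Assumption: enone 20 and Grignard reagent 4 are bought, and the route is written for the enantiomer of the bis(oxazoline) ligand that gives the (S) centre at the malonyl‑bearing ring carbon of 12.

Step 1
Reactants: 1 (E)-but-2-enal
Product: 3 (Z)-2-bromobut-2-enal, via 2,3-dibromobutanal 2 (not isolated)
Conditions: Br2, CH2Cl2, 0 °C; then Et3N, 0 °C → rt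
Reagents that add atoms: bromine, BrBr
Why: Alkene bromination followed by E1cB dehydrobromination (α‑bromination of an enal); the conjugated product should form with methyl trans to the formyl group (Z).

Step 2
Reactants: 3 (Z)-2-bromobut-2-enal; 4 (trimethylsilyl)methylmagnesium chloride
Product: 6 (Z)-2-[(trimethylsilyl)methyl]but-2-enal, via (trimethylsilyl)methylzinc chloride 5 (not isolated)
Conditions: 4, ZnCl2, THF, 0 °C; then 3, Pd(PPh3)4 (3 mol%), THF, rt
Reagents that add atoms: none
Why: Negishi cross‑coupling after Mg→Zn transmetalation; the organozinc has no β‑hydrogen, tolerates the aldehyde, and the vinyl bromide should couple with retention, leaving methyl cis to CH2Si.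

Step 3
Reactants: 6 (Z)-2-[(trimethylsilyl)methyl]but-2-enal; 7 dimethyl malonate
Product: 8 dimethyl 2-{(2Z)-2-[(trimethylsilyl)methyl]but-2-en-1-ylidene}propanedioate
Conditions: piperidine (10 mol%), AcOH (10 mol%), 4 Å MS, toluene, 50 °C
Reagents that add atoms: none
Why: Knoevenagel condensation; the two esters are identical so no new stereo‑element arises, and the allylsilane geometry is not touched.

Step 4
Reactants: 8 dimethyl 2-{(2Z)-2-[(trimethylsilyl)methyl]but-2-en-1-ylidene}propanedioate; 9 benzyl vinyl ether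
Product: 12 dimethyl 2-[(1S,3R,4R)-4-(benzyloxy)-3-methyl-2-methylidenecyclopentyl]propanedioate, via oxocarbenium zwitterion 10 (not isolated), via cyclised malonate enolate 11 (not isolated)
Conditions: 9 (3 equiv), [Cu(t-Bu-box)](SbF6)2 (10 mol%; t-Bu-box = 2,2'-(propane-2,2-diyl)bis[4-tert-butyl-4,5-dihydro-1,3-oxazole], as the single enantiomer that delivers 12), 4 Å MS, CH2Cl2, −78 → −20 °C; pH 7 buffer
Reagents that add atoms: none
Why: Proposed new method: chelation of the malonate by the divalent copper–bis(oxazoline) complex makes C5 of 8 electrophilic, the CH2 terminus of 9 adds there (Mukaiyama–Michael‑type addition of an enol ether) to give zwitterion 10, and its benzyl oxocarbenium carbon (C3) is captured by the γ‑carbon (C2) of the (Z)‑crotylsilane in a Hosomi–Sakurai closure that passes Me3Si+ to the malonate enolate (turnover) and leaves the exocyclic methylene. The closest known reaction types are the copper–bis(oxazoline)‑catalysed Mukaiyama–Michael addition to alkylidene malonates, the Lewis‑acid [2+2] and [4+2] reactions of vinyl ethers with alkylidene malonates that pass through the same zwitterion, and the methylenecyclopentane annulation of 2‑(silylmethyl)allyl units onto carbonyl or oxocarbenium carbons. The cyclopentane closes by 5‑exo‑trig attack on the oxocarbenium carbon with the allylsilane reacting in its 2‑(silylmethyl)allyl mode; the irreversible desilylation should drain the reversible cyclobutane and dihydropyran adducts. C5 is set by the catalyst (the chelated malonate exposes one face of the C=C); C2 and C3 follow from an envelope transition state in which the malonyl group, the methyl group (cis to CH2Si in the Z‑silane) and the benzyloxy group of the E‑oxocarbenium are all pseudoequatorial, which should give C5/C2 cis and C2/C3 trans. The step needs 1,4‑ rather than 1,6‑addition to the dienyl malonate and attack by the vinyl ether rather than by a second allylsilane; chelation puts the activation next to C5, the δ‑carbon is trisubstituted and is the electron‑rich end of the allylsilane, and the free vinyl ether is more nucleophilic than the acceptor‑conjugated allylsilane.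

Step 5
Reactants: 12 dimethyl 2-[(1S,3R,4R)-4-(benzyloxy)-3-methyl-2-methylidenecyclopentyl]propanedioate
Product: 14 dimethyl 2-[(1R,2R,3R,4R)-4-(benzyloxy)-2-(hydroxymethyl)-3-methylcyclopentyl]propanedioate, via B-alkyl-9-borabicyclononane adduct 13 (not isolated)
Conditions: 9-BBN (1.5 equiv), THF, 0 °C → rt; then 30% H2O2, aq. NaOAc, 0 °C → rt
Reagents that add atoms: hydrogen peroxide, OO
Why: Anti‑Markovnikov hydroboration–oxidation of the 1,1‑disubstituted alkene; the borane should add anti to the flanking methyl and malonyl groups (all‑cis epimer drawn), but either epimer serves because this centre is reset in step 6.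

Step 6
Reactants: 14 dimethyl 2-[(1R,2R,3R,4R)-4-(benzyloxy)-2-(hydroxymethyl)-3-methylcyclopentyl]propanedioate
Product: 16 dimethyl 2-[(1R,2S,3R,4R)-4-(benzyloxy)-2-formyl-3-methylcyclopentyl]propanedioate, via all-cis aldehyde 15 (not isolated)
Conditions: 1,1,1-triacetoxy-1,1-dihydro-1,2-benziodoxol-3(1H)-one (DMP), CH2Cl2, rt; aqueous work-up; then DBU (0.2 equiv), CH2Cl2, rt
Reagents that add atoms: none
Why: Periodinane oxidation followed by base‑mediated epimerisation through the enolate; thermodynamic control should place the formyl group trans to both cis‑disposed neighbours, which sets C1.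

Step 7
Reactants: 16 dimethyl 2-[(1R,2S,3R,4R)-4-(benzyloxy)-2-formyl-3-methylcyclopentyl]propanedioate
Product: 17 2-[(1R,2S,3R,4R)-4-(benzyloxy)-2-(hydroxymethyl)-3-methylcyclopentyl]propane-1,3-diol
Conditions: LiAlH4, THF, 0 °C → rt; aqueous work-up
Reagents that add atoms: none
Why: Hydride reduction of the aldehyde and of both malonate esters (LiAlH4 reduction); the aldehyde is reduced first, so the epimerisable centre is fixed.

Step 8
Reactants: 17 2-[(1R,2S,3R,4R)-4-(benzyloxy)-2-(hydroxymethyl)-3-methylcyclopentyl]propane-1,3-diol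
Product: 18 [(1S,2R,3R,5R)-3-(benzyloxy)-5-(2,2-dimethyl-1,3-dioxan-5-yl)-2-methylcyclopentyl]methanol
Conditions: Me2C(OMe)2, PPTS (5 mol%), acetone, rt
Reagents that add atoms: 2,2-dimethoxypropane, COC(C)(C)OC
Why: Transketalisation (acetonide formation) should be selective for the 1,3‑diol, which closes a six‑membered 1,3‑dioxane, and leave the lone primary hydroxyl free.

Step 9
Reactants: 18 [(1S,2R,3R,5R)-3-(benzyloxy)-5-(2,2-dimethyl-1,3-dioxan-5-yl)-2-methylcyclopentyl]methanol
Product: 19 (1R,2R,3S,4R)-4-(2,2-dimethyl-1,3-dioxan-5-yl)-3-(hydroxymethyl)-2-methylcyclopentan-1-ol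
Conditions: H2 (1 atm), Pd(OH)2/C, EtOAc, rt
Reagents that add atoms: none
Why: Hydrogenolysis of the benzyl ether under neutral conditions, which the acetonide should survive.

Step 10
Reactants: 20 (3aR,6aR)-2,2-dimethyl-3a,6a-dihydro-4H-cyclopenta[d][1,3]dioxol-4-one
Product: 21 (3aR,6aR)-2,2-dimethyltetrahydro-4H-cyclopenta[d][1,3]dioxol-4-one
Conditions: H2 (1 atm), 10% Pd/C, EtOAc, rt
Reagents that add atoms: none
Why: Heterogeneous hydrogenation of the enone C=C; no stereocentre is made or touched.

Step 11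
Reactants: 21 (3aR,6aR)-2,2-dimethyltetrahydro-4H-cyclopenta[d][1,3]dioxol-4-one; 22 methyl bromoacetate
Product: 24 methyl 2-[(3aR,5S,6aR)-2,2-dimethyl-4-oxotetrahydro-3aH-cyclopenta[d][1,3]dioxol-5-yl]acetate, via lithium enolate 23 (not isolated)
Conditions: LiN(SiMe3)2, THF, −78 °C; then 22, −78 → −40 °C
Reagents that add atoms: none
Why: Kinetic enolate alkylation; deprotonation should occur at the CH2 rather than at the oxygenated α‑carbon, and the electrophile should enter on the convex face anti to the dioxolane, which sets the (5S) centre.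

Step 12
Reactants: 24 methyl 2-[(3aR,5S,6aR)-2,2-dimethyl-4-oxotetrahydro-3aH-cyclopenta[d][1,3]dioxol-5-yl]acetate; 25 ethyltriphenylphosphonium bromide
Product: 27 methyl 2-[(3aS,4E,5S,6aR)-4-ethylidene-2,2-dimethyltetrahydro-3aH-cyclopenta[d][1,3]dioxol-5-yl]acetate, via ethylidenetriphenylphosphorane 26 (not isolated)
Conditions: 25, KOC(CH3)3, THF, 0 °C; then 24, 0 °C → rt
Reagents that add atoms: none
Why: Wittig olefination; the E isomer (methyl on the side of C5, away from the oxygenated carbon) is the one needed and is expected because the ring‑locked C–O bond lies near the olefin plane while C5 can turn its hydrogen into it; this selectivity is not secured (see risks).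

Step 13
Reactants: 27 methyl 2-[(3aS,4E,5S,6aR)-4-ethylidene-2,2-dimethyltetrahydro-3aH-cyclopenta[d][1,3]dioxol-5-yl]acetate
Product: 28 2-[(3aS,4E,5S,6aR)-4-ethylidene-2,2-dimethyltetrahydro-3aH-cyclopenta[d][1,3]dioxol-5-yl]acetic acid
Conditions: LiOH, THF–H2O, rt; then 1 M HCl to pH 4, 0 °C
Reagents that add atoms: lithium hydroxide, [Li+].[OH-]
Why: Saponification; the stereocentre is β to the carboxyl group and the acetonide is base‑stable.

Step 14
Reactants: 19 (1R,2R,3S,4R)-4-(2,2-dimethyl-1,3-dioxan-5-yl)-3-(hydroxymethyl)-2-methylcyclopentan-1-ol; 28 2-[(3aS,4E,5S,6aR)-4-ethylidene-2,2-dimethyltetrahydro-3aH-cyclopenta[d][1,3]dioxol-5-yl]acetic acid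
Product: 30 diester of 19 (both hydroxyl groups acylated by 28), via primary monoester 29 (not isolated)
Conditions: 28 (2.4 equiv), N,N'-diisopropylcarbodiimide (2.6 equiv), DMAP (0.3 equiv), CH2Cl2, 0 °C → 40 °C
Reagents that add atoms: none
Why: Steglich esterification; the primary hydroxyl should react first and the secondary one on warming, with no stereocentre at risk.

Step 15
Reactants: 30 diester of 19 with 28
Product: 31 hexaol: the diester, at the ring OH and the 3‑CH2OH of (1R,2R,3S,4R)-4-(1,3-dihydroxypropan-2-yl)-3-(hydroxymethyl)-2-methylcyclopentan-1-ol, with 2-[(1S,2E,3S,4R)-2-ethylidene-3,4-dihydroxycyclopentyl]acetic acid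
Conditions: 1 M aq. HCl–THF (1:3), rt
Reagents that add atoms: none
Why: Acid‑catalysed acetal hydrolysis of the three acetonides; the esters should survive, and lactonisation onto the side‑chain diols is geometrically excluded (hydroxyls trans to the acetate arm).

Step 16
Reactants: 31 hexaol
Product: 32 target CNP0313563.1
Conditions: NaIO4 (2.4 equiv), THF–H2O (pH 7 buffer), 0 °C → rt
Reagents that add atoms: none
Why: Periodate glycol cleavage; only the two cis‑1,2‑diols react, each giving the (E)‑enal and the CH2CHO arm, while the 1,3‑diol, the esters, the olefin geometry and all stereocentres are left as they are.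

**Compound list**
1 | (E)-but-2-enal | C/C=C/C=O | starting material
2 | (2R*,3S*)-2,3-dibromobutanal (racemic) | C[C@H](Br)[C@H](Br)C=O | intermediate
3 | (Z)-2-bromobut-2-enal | C/C=C(\Br)C=O | intermediate
4 | (trimethylsilyl)methylmagnesium chloride | C[Si](C)(C)C[Mg]Cl | starting material
5 | (trimethylsilyl)methylzinc chloride | C[Si](C)(C)C[Zn]Cl | intermediate
6 | (Z)-2-[(trimethylsilyl)methyl]but-2-enal | C/C=C(\C[Si](C)(C)C)C=O | intermediate
7 | dimethyl malonate | COC(=O)CC(=O)OC | starting material
8 | dimethyl 2-{(2Z)-2-[(trimethylsilyl)methyl]but-2-en-1-ylidene}propanedioate | C/C=C(\C[Si](C)(C)C)C=C(C(=O)OC)C(=O)OC | intermediate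
9 | benzyl vinyl ether | C=COCc1ccccc1 | starting material
10 | (S)-Michael adduct, benzyl oxocarbenium ion with copper-bound malonate enolate (drawn metal-free, carbanion form) | C/C=C(\C[Si](C)(C)C)[C@@H](CC=[O+]Cc1ccccc1)[C-](C(=O)OC)C(=O)OC | intermediate
11 | cyclised malonate enolate (drawn as the carbanion; held as silyl or copper enolate) | C=C1[C@@H](C)[C@H](OCc2ccccc2)C[C@H]1[C-](C(=O)OC)C(=O)OC | intermediate
12 | dimethyl 2-[(1S,3R,4R)-4-(benzyloxy)-3-methyl-2-methylidenecyclopentyl]propanedioate | C=C1[C@@H](C)[C@H](OCc2ccccc2)C[C@H]1C(C(=O)OC)C(=O)OC | intermediate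
13 | B-alkyl-9-borabicyclo[3.3.1]nonane adduct of 12 (boron on the exocyclic CH2) | C1CC2CCCC(C1)B2C[C@H]1[C@@H](C)[C@H](OCc3ccccc3)C[C@H]1C(C(=O)OC)C(=O)OC | intermediate
14 | dimethyl 2-[(1R,2R,3R,4R)-4-(benzyloxy)-2-(hydroxymethyl)-3-methylcyclopentyl]propanedioate (expected epimer) | OC[C@H]1[C@@H](C)[C@H](OCc2ccccc2)C[C@H]1C(C(=O)OC)C(=O)OC | intermediate
15 | dimethyl 2-[(1R,2R,3R,4R)-4-(benzyloxy)-2-formyl-3-methylcyclopentyl]propanedioate | O=C[C@H]1[C@@H](C)[C@H](OCc2ccccc2)C[C@H]1C(C(=O)OC)C(=O)OC | intermediate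
16 | dimethyl 2-[(1R,2S,3R,4R)-4-(benzyloxy)-2-formyl-3-methylcyclopentyl]propanedioate | O=C[C@@H]1[C@@H](C)[C@H](OCc2ccccc2)C[C@H]1C(C(=O)OC)C(=O)OC | intermediate
17 | 2-[(1R,2S,3R,4R)-4-(benzyloxy)-2-(hydroxymethyl)-3-methylcyclopentyl]propane-1,3-diol | OC[C@@H]1[C@@H](C)[C@H](OCc2ccccc2)C[C@H]1C(CO)CO | intermediate
18 | [(1S,2R,3R,5R)-3-(benzyloxy)-5-(2,2-dimethyl-1,3-dioxan-5-yl)-2-methylcyclopentyl]methanol | OC[C@@H]1[C@@H](C)[C@H](OCc2ccccc2)C[C@H]1C3COC(C)(C)OC3 | intermediate
19 | (1R,2R,3S,4R)-4-(2,2-dimethyl-1,3-dioxan-5-yl)-3-(hydroxymethyl)-2-methylcyclopentan-1-ol | OC[C@@H]1[C@@H](C)[C@H](O)C[C@H]1C2COC(C)(C)OC2 | intermediate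
20 | (3aR,6aR)-2,2-dimethyl-3a,6a-dihydro-4H-cyclopenta[d][1,3]dioxol-4-one | O=C1[C@@H]2OC(C)(C)O[C@@H]2C=C1 | starting material
21 | (3aR,6aR)-2,2-dimethyltetrahydro-4H-cyclopenta[d][1,3]dioxol-4-one | O=C1[C@@H]2OC(C)(C)O[C@@H]2CC1 | intermediate
22 | methyl bromoacetate | COC(=O)CBr | starting material
23 | lithium enolate of 21 (enolised toward the CH2) | [Li]OC=1[C@@H]2OC(C)(C)O[C@@H]2CC=1 | intermediate
24 | methyl 2-[(3aR,5S,6aR)-2,2-dimethyl-4-oxotetrahydro-3aH-cyclopenta[d][1,3]dioxol-5-yl]acetate | O=C1[C@@H]2OC(C)(C)O[C@@H]2C[C@H]1CC(=O)OC | intermediate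
25 | ethyltriphenylphosphonium bromide | CC[P+](c1ccccc1)(c1ccccc1)c1ccccc1.[Br-] | starting material
26 | ethylidenetriphenylphosphorane | CC=P(c1ccccc1)(c1ccccc1)c1ccccc1 | intermediate
27 | methyl 2-[(3aS,4E,5S,6aR)-4-ethylidene-2,2-dimethyltetrahydro-3aH-cyclopenta[d][1,3]dioxol-5-yl]acetate | C/C=C1/[C@@H]2OC(C)(C)O[C@@H]2C[C@H]1CC(=O)OC | intermediate
28 | 2-[(3aS,4E,5S,6aR)-4-ethylidene-2,2-dimethyltetrahydro-3aH-cyclopenta[d][1,3]dioxol-5-yl]acetic acid | C/C=C1/[C@@H]2OC(C)(C)O[C@@H]2C[C@H]1CC(=O)O | intermediate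
29 | monoester of 19 (primary hydroxyl acylated by 28) | C/C=C1/[C@@H]2OC(C)(C)O[C@@H]2C[C@H]1CC(=O)OC[C@@H]3[C@@H](C)[C@H](O)C[C@H]3C4COC(C)(C)OC4 | intermediate
30 | diester of 19 (both hydroxyl groups acylated by 28) | C/C=C1/[C@@H]2OC(C)(C)O[C@@H]2C[C@H]1CC(=O)OC[C@@H]3[C@@H](C)[C@H](OC(=O)C[C@@H]5C[C@H]6OC(C)(C)O[C@H]6/C5=C/C)C[C@H]3C4COC(C)(C)OC4 | intermediate
31 | hexaol: diester of (1R,2R,3S,4R)-4-(1,3-dihydroxypropan-2-yl)-3-(hydroxymethyl)-2-methylcyclopentan-1-ol with 2-[(1S,2E,3S,4R)-2-ethylidene-3,4-dihydroxycyclopentyl]acetic acid | C/C=C1/[C@H](O)[C@H](O)C[C@H]1CC(=O)OC[C@@H]2[C@@H](C)[C@H](OC(=O)C[C@@H]3C[C@@H](O)[C@@H](O)/C3=C/C)C[C@H]2C(CO)CO | intermediate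
32 | CNP0313563.1 | C/C=C(/C=O)[C@@H](CC=O)CC(=O)OC[C@@H]1[C@@H](C)[C@H](OC(=O)C[C@H](CC=O)/C(C=O)=C\C)C[C@H]1C(CO)CO | target

**Step count and risks**
Total: 16 steps. Longest linear sequence: 12 steps (steps 1–9, then 14–16); the acid branch (steps 10–13) is 4 steps.

Most likely to fail:

Step 4. The vinyl ether may add to the δ‑carbon of the dienyl malonate (1,6‑addition or a formal [4+2] across the diene) instead of to C5. The zwitterion may also rest as cyclobutane or dihydropyran adducts, the vinyl ether may polymerise under the Lewis acid, or the catalyst may give poor facial selectivity on a dienyl malonate. The fallback makes the two bonds one after the other with known reactions. Compound 8 would be treated with 1-(ethylsulfanyl)-1-(trimethylsilyloxy)ethene under the same copper–bis(oxazoline) catalyst (whichever enantiomer delivers F1) with (CF3)2CHOH as silyl acceptor (catalytic enantioselective Mukaiyama–Michael addition to an alkylidene malonate) to give the thioester dimethyl 2-[(3S,4Z)-1-(ethylsulfanyl)-1-oxo-4-[(trimethylsilyl)methyl]hex-4-en-3-yl]propanedioate F1. Fukuyama reduction (Et3SiH, 10% Pd/C, acetone) would give the aldehyde dimethyl 2-[(3S,4Z)-1-oxo-4-[(trimethylsilyl)methyl]hex-4-en-3-yl]propanedioate F2. BF3·OEt2 in CH2Cl2 at −78 °C would close the ring by an intramolecular Hosomi–Sakurai reaction to the cyclopentanol dimethyl 2-[(1S,3R,4R)-4-hydroxy-3-methyl-2-methylidenecyclopentyl]propanedioate F3. Benzylation with benzyl 2,2,2-trichloroacetimidate and catalytic CF3SO3H would rejoin the route at 12.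

Step 12. The Wittig reaction may give the wrong olefin geometry or a mixture, and the basic ylide may enolise the ketone, with epimerisation or β‑elimination of the acetonide oxygen. The fallback separates the geometry‑determining intermediates. Ketone 24 would be treated with lithiated ethyl(diphenyl)phosphine oxide (THF, −78 °C). The diastereomer in which the syn‑periplanar P–C–C–O arrangement puts the methyl group on the side of C5, methyl 2-[(3aR,5S,6aR)-4-[1-(diphenylphosphoryl)ethyl]-4-hydroxy-2,2-dimethyltetrahydro-3aH-cyclopenta[d][1,3]dioxol-5-yl]acetate F4, would be separated by chromatography. NaH in DMF (stereospecific syn‑elimination, Horner–Wittig reaction) would then give 27 as a single olefin isomer.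

Step 11. Deprotonation may compete at the oxygenated α‑carbon, with β‑elimination of the acetonide oxygen, or the enolate may equilibrate and be alkylated twice. The fallback avoids the enolate. Enone 20 would be iodinated (I2, pyridine, CH2Cl2) to (3aR,6aR)-5-iodo-2,2-dimethyl-3a,6a-dihydro-4H-cyclopenta[d][1,3]dioxol-4-one F5. Coupling with the Reformatsky reagent BrZnCH2CO2CH3 under Pd(PPh3)4 catalysis would give methyl 2-[(3aR,6aR)-2,2-dimethyl-4-oxo-3a,6a-dihydro-4H-cyclopenta[d][1,3]dioxol-5-yl]acetate F6. Hydrogenation (H2, 10% Pd/C) and equilibration of the α‑centre with DBU to the trans isomer would rejoin the route at 24.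

**Further compounds**
F1 | step 4 | dimethyl 2-[(3S,4Z)-1-(ethylsulfanyl)-1-oxo-4-[(trimethylsilyl)methyl]hex-4-en-3-yl]propanedioate | C/C=C(\C[Si](C)(C)C)[C@@H](CC(=O)SCC)C(C(=O)OC)C(=O)OC
F2 | step 4 | dimethyl 2-[(3S,4Z)-1-oxo-4-[(trimethylsilyl)methyl]hex-4-en-3-yl]propanedioate | C/C=C(\C[Si](C)(C)C)[C@@H](CC=O)C(C(=O)OC)C(=O)OC
F3 | step 4 | dimethyl 2-[(1S,3R,4R)-4-hydroxy-3-methyl-2-methylidenecyclopentyl]propanedioate | C=C1[C@@H](C)[C@H](O)C[C@H]1C(C(=O)OC)C(=O)OC
F4 | step 12 | methyl 2-[(3aR,5S,6aR)-4-[1-(diphenylphosphoryl)ethyl]-4-hydroxy-2,2-dimethyltetrahydro-3aH-cyclopenta[d][1,3]dioxol-5-yl]acetate (diastereomer leading to the E olefin) | C[C@H](P(=O)(c1ccccc1)c1ccccc1)[C@@]1(O)[C@@H]2OC(C)(C)O[C@@H]2C[C@H]1CC(=O)OC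
F5 | step 11 | (3aR,6aR)-5-iodo-2,2-dimethyl-3a,6a-dihydro-4H-cyclopenta[d][1,3]dioxol-4-one | O=C1[C@@H]2OC(C)(C)O[C@@H]2C=C1I
F6 | step 11 | methyl 2-[(3aR,6aR)-2,2-dimethyl-4-oxo-3a,6a-dihydro-4H-cyclopenta[d][1,3]dioxol-5-yl]acetate | O=C1[C@@H]2OC(C)(C)O[C@@H]2C=C1CC(=O)OC
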